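**Retrosynthetic overview**

1. The last bonds cut are the six O–CH3 bonds (BBr3), then the dioxin O–C9 bond (intramolecular Ullmann coupling of a hydroquinone), then the two aryl ether bonds on ring A; this leads back to 2,3-dibromo-5-methoxy-1,4-benzoquinone, 3,5-dimethoxyphenol and a 9-bromodibenzofuran-8-ol.
2. The dibenzofuran is opened through its furan ring at C9a–C9b and C4a–O, giving an O-aryl hydroxylamine (ring C) and phloroglucinol (ring D): an oxygen version of the Fischer indole synthesis.
3. Structural feature used: ring D (C1, C2, C3, C4, C4a, C9b) is a 1,3,5-trioxygenated benzene in which the oxygen-bearing C4a and the aryl-bearing C9b are neighbours, so it corresponds to phloroglucinol reacting as a ketone at one carbon and through the adjacent carbon; ring A carries two oxygens para to each other (the carbon holding the dioxin oxygen bound to C9 and the carbon holding the hydroxyl beside the ring-E ether), so it corresponds to a 1,4-quinone.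
4. Ring order: rings C, D, A and E are bought as benzenes; the furan ring is made first (C–C, then C–O), ring E and then the dibenzofuran are attached to ring A, the dioxin ring is closed, and deprotection follows.

Key step: step 3

Remark on the chemistry: the target is achiral (no stereocentre, no stereogenic double bond), so no stereocontrol is needed; the C=N geometry of imidate 3 is left open because the group is cleaved in step 3. Dibenzofuran locants (C1–C4, C4a, O5, C5a, C6–C9, C9a, C9b) are used for the tricycle. Ring A is the pentaoxygenated benzene, ring B the 1,4-dioxin, ring C the central benzene, ring D the outer benzene of the dibenzofuran, ring E the pendant phenoxy ring.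

**Route**

Step 1
Reactants: 1 4-bromo-2-methoxyphenol
Product: 2 1-(benzyloxy)-4-bromo-2-methoxybenzene
Conditions: BnBr, K2CO3, DMF, 25 °C
Reagents that add atoms: benzyl bromide, BrCc1ccccc1
Why: Williamson ether synthesis; the phenoxide of 1 displaces bromide from benzyl bromide while the aryl bromide stays untouched.

Step 2
Reactants: 2 1-(benzyloxy)-4-bromo-2-methoxybenzene
Product: 3 ethyl N-[4-(benzyloxy)-3-methoxyphenoxy]acetimidate
Conditions: ethyl N-hydroxyacetimidate, [Pd(allyl)Cl]2 (cat.), t-BuBrettPhos (cat.), Cs2CO3, toluene, 65 °C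
Reagents that add atoms: ethyl N-hydroxyacetimidate, CCOC(C)=NO
Why: Pd-catalysed C–O cross-coupling (Buchwald-type O-arylation of an N-hydroxy imidate); the bulky biarylphosphine allows C–O reductive elimination from the electron-rich aryl bromide, and the imidate masks the hydroxylamine nitrogen.

Step 3
Reactants: 3 ethyl N-[4-(benzyloxy)-3-methoxyphenoxy]acetimidate; 4 phloroglucinol (5 equiv)
Product: 8 8-(benzyloxy)-7-methoxydibenzo[b,d]furan-1,3-diol, via aryloxyamine 5 (not isolated), via N,O-diarylhydroxylamine 6 (not isolated), via aminohydroxybiaryl 7 (not isolated)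
Conditions: HCl (4 M in 1,4-dioxane, 3 equiv), H2O (3 equiv), degassed 1,4-dioxane, Ar, 20 °C then 70 °C
Reagents that add atoms: none
Why: Proposed new method: aqueous HCl hydrolyses the imidate to the aryloxyammonium salt of 5 (ethyl acetate leaves), which condenses with the triketone tautomer of phloroglucinol, as hydroxylamine and arylamines are known to do, giving an O-aryl oxime whose aromatic tautomer is the N,O-diarylhydroxylamine 6; the weak N–O bond then breaks in a [3,3]-sigmatropic shift that joins the ring-C carbon ortho to oxygen (future C9a) to an ortho carbon of the phloroglucinol ring (future C9b), and rearomatisation gives the 2-amino-2'-hydroxybiaryl 7. The closest known reaction types are the acid-promoted rearrangement–cyclisation of O-aryl oxime ethers of ketones and cyclic 1,3-diketones to benzofurans and the [3,3] rearrangement of N,O-diarylhydroxylamines to 2-amino-2'-hydroxybiaryls; the untested element is phloroglucinol itself as the carbonyl partner. The furan ring is the only ring closed: its C9a–C9b bond comes from the sigmatropic shift and its C4a–O bond from 5-exo-trig addition of the new phenol oxygen to the iminium (keto-type) tautomer of the 5-aminoresorcinol ring, after which ammonia is lost and the dibenzofuran aromatises. No stereocentre is formed. The step needs C–C bond formation at the ring-C carbon para to the methoxy group rather than at the carbon lying between the aminooxy and methoxy groups; the 3-methoxy-4-benzyloxy pattern should secure this sterically and electronically (the behaviour of meta-donor arylhydrazines in the Fischer indole synthesis), and the two ortho carbons of phloroglucinol are equivalent. The excess of phloroglucinol should limit reaction to one carbonyl, and the product diol, much less ketonic than phloroglucinol, should not condense again.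

Step 4
Reactants: 8 8-(benzyloxy)-7-methoxydibenzo[b,d]furan-1,3-diol
Product: 9 8-(benzyloxy)-1,3,7-trimethoxydibenzo[b,d]furan
Conditions: Me2SO4, K2CO3, acetone, reflux
Reagents that add atoms: dimethyl sulfate, COS(=O)(=O)OC
Why: Williamson-type O-methylation of both phenols; dimethyl sulfate with K2CO3 in acetone favours O- over C-methylation of the resorcinol-type ring.

Step 5
Reactants: 9 8-(benzyloxy)-1,3,7-trimethoxydibenzo[b,d]furan
Product: 10 1,3,7-trimethoxydibenzo[b,d]furan-8-ol
Conditions: H2 (1 atm), Pd/C, EtOAc/MeOH, 25 °C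
Reagents that add atoms: none
Why: Catalytic hydrogenolysis of the benzyl aryl ether, carried out before any halogen is present; methyl ethers and the dibenzofuran are inert.

Step 6
Reactants: 10 1,3,7-trimethoxydibenzo[b,d]furan-8-ol
Product: 11 9-bromo-1,3,7-trimethoxydibenzo[b,d]furan-8-ol
Conditions: NBS (1.0 equiv, added slowly), i-Pr2NH (cat.), CH2Cl2, −78 to −40 °C
Reagents that add atoms: N-bromosuccinimide, O=C1CCC(=O)N1Br
Why: Amine-catalysed ortho-bromination of a phenol (electrophilic aromatic substitution in which an N-bromoamine is delivered to the hydrogen-bonded phenol/ammonium phenoxide pair); C9 is the only free position ortho to the 8-OH and the para position (C5a) is substituted, while low temperature and slow addition should keep the methyl-ether-activated carbons of ring D from reacting.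

Step 7
Reactants: 12 5-bromovanillin (3-bromo-4-hydroxy-5-methoxybenzaldehyde)
Product: 13 2,3-dibromo-4-hydroxy-5-methoxybenzaldehyde
Conditions: Br2, Fe powder (cat.), AcOH, 60 °C
Reagents that add atoms: bromine, BrBr
Why: Electrophilic aromatic bromination; the methoxy group directs the second bromine to its para position, the carbon between the formyl-bearing and the bromine-bearing carbons.

Step 8
Reactants: 13 2,3-dibromo-4-hydroxy-5-methoxybenzaldehyde
Product: 14 2,3-dibromo-5-methoxybenzene-1,4-diol
Conditions: H2O2 (30% aq), H3BO3, H2SO4 (cat.), THF, 25 °C, N2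
Reagents that add atoms: hydrogen peroxide, OO
Why: Dakin oxidation; the para-hydroxyl promotes aryl migration in the peroxide adduct of the aldehyde (Baeyer–Villiger-type) and the aryl formate is hydrolysed to the hydroquinone.

Step 9
Reactants: 14 2,3-dibromo-5-methoxybenzene-1,4-diol
Product: 15 2,3-dibromo-5-methoxy-1,4-benzoquinone
Conditions: Ag2O, MgSO4, Et2O, 25 °C
Reagents that add atoms: none
Why: Two-electron oxidation of a para-hydroquinone to the quinone under neutral, anhydrous conditions that leave the C–Br bonds and the methoxy group intact.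

Step 10
Reactants: 15 2,3-dibromo-5-methoxy-1,4-benzoquinone; 16 3,5-dimethoxyphenol (1.0 equiv, added slowly)
Product: 17 3-bromo-2-(3,5-dimethoxyphenoxy)-5-methoxy-1,4-benzoquinone
Conditions: K2CO3, DMF, −30 to 0 °C
Reagents that add atoms: none
Why: Addition–elimination (vinylogous acyl substitution) on a haloquinone; C2–Br, para to C5–OMe, is the β-carbon of the C4 carbonyl, which is only cross-conjugated to the methoxy group, whereas C3–Br is β to the C1 carbonyl deactivated as a vinylogous ester (MeO–C5=C6–C1=O), so the phenoxide should enter at C2, and the new aryloxy group then deactivates the quinone against a second substitution.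

Step 11
Reactants: 17 3-bromo-2-(3,5-dimethoxyphenoxy)-5-methoxy-1,4-benzoquinone; 11 9-bromo-1,3,7-trimethoxydibenzo[b,d]furan-8-ol
Product: 18 2-(3,5-dimethoxyphenoxy)-3-[(9-bromo-1,3,7-trimethoxydibenzo[b,d]furan-8-yl)oxy]-5-methoxy-1,4-benzoquinone
Conditions: Cs2CO3, DMF, 0 to 25 °C
Reagents that add atoms: none
Why: Second addition–elimination at the remaining quinone C–Br; the phenoxide of 11 has both ortho carbons and the para carbon substituted, so it can react only through oxygen, and the unactivated aryl bromide at C9 is inert to nucleophilic substitution.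

Step 12
Reactants: 18 2-(3,5-dimethoxyphenoxy)-3-[(9-bromo-1,3,7-trimethoxydibenzo[b,d]furan-8-yl)oxy]-5-methoxy-1,4-benzoquinone
Product: 19 3-[(9-bromo-1,3,7-trimethoxydibenzo[b,d]furan-8-yl)oxy]-2-(3,5-dimethoxyphenoxy)-5-methoxybenzene-1,4-diol
Conditions: Na2S2O4, THF/H2O, 25 °C, Ar; used at once
Reagents that add atoms: none
Why: Dithionite reduction of the quinone to the hydroquinone; aryl bromide and ether bonds are unaffected.

Step 13
Reactants: 19 3-[(9-bromo-1,3,7-trimethoxydibenzo[b,d]furan-8-yl)oxy]-2-(3,5-dimethoxyphenoxy)-5-methoxybenzene-1,4-diol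
Product: 20 hexacyclic hexamethyl ether of the target (ring-E, ring-D and ring-C hydroxyls and the ring-A hydroxyl beside the dioxin as methyl ethers; only the ring-A hydroxyl beside the ring-E ether free)
Conditions: CuCl (20 mol %), 2,2,6,6-tetramethylheptane-3,5-dione (40 mol %), Cs2CO3, degassed NMP (0.02 M), 110 °C, Ar
Reagents that add atoms: none
Why: Intramolecular Ullmann C–O coupling catalysed by monovalent copper; only the hydroquinone hydroxyl ortho to the dibenzofuranyl ether can reach C9 (six-membered dioxin ring), while the para hydroxyl would require an impossible meta-bridged ring and stays free.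

Step 14
Reactants: 20 hexacyclic hexamethyl ether of the target
Product: 21 target CNP0256302.0
Conditions: BBr3 (excess), CH2Cl2, −78 to 25 °C, Ar; then H2O
Reagents that add atoms: none
Why: Lewis-acid cleavage of aryl methyl ethers by BBr3 (boron coordination to oxygen, bromide attack at methyl); the diaryl ether, dioxin and furan C–O bonds carry no sp3 carbon and should survive.

**Compound list**

1 | 4-bromo-2-methoxyphenol | COc1cc(Br)ccc1O | starting material
2 | 1-(benzyloxy)-4-bromo-2-methoxybenzene | COc1cc(Br)ccc1OCc1ccccc1 | intermediate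
3 | ethyl N-[4-(benzyloxy)-3-methoxyphenoxy]acetimidate | CCOC(C)=NOc1ccc(OCc2ccccc2)c(OC)c1 | intermediate
4 | phloroglucinol (benzene-1,3,5-triol) | Oc1cc(O)cc(O)c1 | starting material
5 | O-[4-(benzyloxy)-3-methoxyphenyl]hydroxylamine (aryloxyamine, present as its hydrochloride) | NOc1ccc(OCc2ccccc2)c(OC)c1 | intermediate (not isolated)
6 | 5-{[4-(benzyloxy)-3-methoxyphenoxy]amino}benzene-1,3-diol (N,O-diarylhydroxylamine) | Oc1cc(O)cc(NOc2ccc(OCc3ccccc3)c(OC)c2)c1 | intermediate (not isolated)
7 | 6-amino-5'-(benzyloxy)-4'-methoxybiphenyl-2,2',4-triol (aminohydroxybiaryl) | Nc1cc(O)cc(O)c1-c1cc(OCc2ccccc2)c(OC)cc1O | intermediate (not isolated)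
8 | 8-(benzyloxy)-7-methoxydibenzo[b,d]furan-1,3-diol | Oc1cc(O)c2c(c1)oc1cc(OC)c(OCc3ccccc3)cc21 | intermediate
9 | 8-(benzyloxy)-1,3,7-trimethoxydibenzo[b,d]furan | COc1cc(OC)c2c(c1)oc1cc(OC)c(OCc3ccccc3)cc21 | intermediate
10 | 1,3,7-trimethoxydibenzo[b,d]furan-8-ol | COc1cc(OC)c2c(c1)oc1cc(OC)c(O)cc21 | intermediate
11 | 9-bromo-1,3,7-trimethoxydibenzo[b,d]furan-8-ol | COc1cc(OC)c2c(c1)oc1cc(OC)c(O)c(Br)c21 | intermediate
12 | 5-bromovanillin (3-bromo-4-hydroxy-5-methoxybenzaldehyde) | COc1cc(C=O)cc(Br)c1O | starting material
13 | 2,3-dibromo-4-hydroxy-5-methoxybenzaldehyde | COc1cc(C=O)c(Br)c(Br)c1O | intermediate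
14 | 2,3-dibromo-5-methoxybenzene-1,4-diol | COc1cc(O)c(Br)c(Br)c1O | intermediate
15 | 2,3-dibromo-5-methoxy-1,4-benzoquinone | COC1=CC(=O)C(Br)=C(Br)C1=O | intermediate
16 | 3,5-dimethoxyphenol | COc1cc(OC)cc(O)c1 | starting material
17 | 3-bromo-2-(3,5-dimethoxyphenoxy)-5-methoxy-1,4-benzoquinone | COC1=CC(=O)C(Oc2cc(OC)cc(OC)c2)=C(Br)C1=O | intermediate
18 | 2-(3,5-dimethoxyphenoxy)-3-[(9-bromo-1,3,7-trimethoxydibenzo[b,d]furan-8-yl)oxy]-5-methoxy-1,4-benzoquinone | COC1=CC(=O)C(Oc2cc(OC)cc(OC)c2)=C(Oc2c(OC)cc3oc4cc(OC)cc(OC)c4c3c2Br)C1=O | intermediate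
19 | 3-[(9-bromo-1,3,7-trimethoxydibenzo[b,d]furan-8-yl)oxy]-2-(3,5-dimethoxyphenoxy)-5-methoxybenzene-1,4-diol | COc1cc(O)c(Oc2cc(OC)cc(OC)c2)c(Oc2c(OC)cc3oc4cc(OC)cc(OC)c4c3c2Br)c1O | intermediate
20 | hexacyclic hexamethyl ether of the target with one free ring-A hydroxyl (beside the ring-E ether) | COc1cc(OC)cc(Oc2c(O)cc(OC)c3c2Oc2c(OC)cc4oc5cc(OC)cc(OC)c5c4c2O3)c1 | intermediate
21 | target CNP0256302.0 (heptahydroxy hexacycle: ring E 3,5-dihydroxyphenoxy on ring A, dioxin ring B, dibenzofuran rings C and D) | Oc1cc(O)cc(Oc2c(O)cc(O)c3c2Oc2c(O)cc4oc5cc(O)cc(O)c5c4c2O3)c1 | target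

**Step count and risks**

Total step count: 14 steps. Longest linear sequence: 10 steps (steps 1–6, then 11–14); the ring-A branch (steps 7–10) joins at step 11.

Steps most likely to fail:

1. Step 3 (the step carrying the new-method label). The electron-rich aryloxyamine may lose its N–O bond before it condenses with phloroglucinol, the condensation may be too slow to compete, or the amino-biaryl may stop short of ring closure. Fallback with known chemistry, setting out from aryl bromide 2 and phenol 16 and returning at 9: Cu-catalysed Ullmann etherification (CuCl, 2,2,6,6-tetramethylheptane-3,5-dione, Cs2CO3, NMP, 120 °C) would give the diaryl ether 1-(benzyloxy)-4-(3,5-dimethoxyphenoxy)-2-methoxybenzene F1. Intramolecular dehydrogenative biaryl coupling catalysed by Pd(OAc)2 (K2CO3, pivalic acid, air, 110 °C) would then close the furan between the ring-C carbon para to the methoxy group and either of the two equivalent ortho carbons of the dimethoxyphenoxy ring, giving 9 directly, so that step 4 falls away.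

2. Step 6. Electrophilic attack at the methyl-ether-activated carbons of ring D (C2, C4) or at C6 may compete with the phenol-directed attack at C9, and over-bromination may follow. Fallback setting out from diol 8 and returning at 11, in which ring D is made electron-poor during the halogenation: acetylation (Ac2O, pyridine) would give 8-(benzyloxy)-7-methoxydibenzo[b,d]furan-1,3-diyl diacetate F2. Hydrogenolysis (H2, Pd/C, EtOAc) would give 8-hydroxy-7-methoxydibenzo[b,d]furan-1,3-diyl diacetate F3. Bromination (NBS, catalytic i-Pr2NH, CH2Cl2, −78 °C), now with the guaiacol ring C as the only activated ring, would give 9-bromo-8-hydroxy-7-methoxydibenzo[b,d]furan-1,3-diyl diacetate F4. Protection of the 8-OH (MOMCl, i-Pr2NEt, CH2Cl2) would give 9-bromo-7-methoxy-8-(methoxymethoxy)dibenzo[b,d]furan-1,3-diyl diacetate F5. Methanolysis of the acetates (K2CO3, MeOH, 0 °C) would give 9-bromo-7-methoxy-8-(methoxymethoxy)dibenzo[b,d]furan-1,3-diol F6. Methylation (Me2SO4, K2CO3, acetone) would give 9-bromo-1,3,7-trimethoxy-8-(methoxymethoxy)dibenzo[b,d]furan F7, and acidic removal of the acetal (HCl, MeOH, 40 °C) would deliver 11.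

3. Step 13. The hydroquinone dianion may be re-oxidised to the quinone by traces of oxygen or copper in a higher oxidation state, and activation of the hindered, electron-rich C9–Br bond may be slow enough for hydrodebromination or intermolecular coupling to take over. Fallback setting out from 19 and returning at 20: selective silylation of the less hindered hydroxyl, the one flanked by the ring-E ether and a C–H (TBSCl 1.0 equiv, imidazole, DMF, 0 °C), would give the mono-silyl ether 3-[(9-bromo-1,3,7-trimethoxydibenzo[b,d]furan-8-yl)oxy]-4-(tert-butyldimethylsilyloxy)-2-(3,5-dimethoxyphenoxy)-5-methoxyphenol... named by position as the 1-O-TBS ether of hydroquinone 19 F8. Pd-catalysed intramolecular C–O coupling of the remaining phenol (Pd(OAc)2, t-BuXPhos, K3PO4, toluene, 100 °C), which avoids a free hydroquinone under base, would give the O-TBS ether of hexacycle 20 F9. Desilylation (Bu4NF, THF, 0 °C) would then give 20.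

**Further compounds**

F1 | step 3 | 1-(benzyloxy)-4-(3,5-dimethoxyphenoxy)-2-methoxybenzene | COc1cc(OC)cc(Oc2ccc(OCc3ccccc3)c(OC)c2)c1
F2 | step 6 | 8-(benzyloxy)-7-methoxydibenzo[b,d]furan-1,3-diyl diacetate | CC(=O)Oc1cc(OC(C)=O)c2c(c1)oc1cc(OC)c(OCc3ccccc3)cc21
F3 | step 6 | 8-hydroxy-7-methoxydibenzo[b,d]furan-1,3-diyl diacetate | CC(=O)Oc1cc(OC(C)=O)c2c(c1)oc1cc(OC)c(O)cc21
F4 | step 6 | 9-bromo-8-hydroxy-7-methoxydibenzo[b,d]furan-1,3-diyl diacetate | CC(=O)Oc1cc(OC(C)=O)c2c(c1)oc1cc(OC)c(O)c(Br)c21
F5 | step 6 | 9-bromo-7-methoxy-8-(methoxymethoxy)dibenzo[b,d]furan-1,3-diyl diacetate | CC(=O)Oc1cc(OC(C)=O)c2c(c1)oc1cc(OC)c(OCOC)c(Br)c21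
F6 | step 6 | 9-bromo-7-methoxy-8-(methoxymethoxy)dibenzo[b,d]furan-1,3-diol | Oc1cc(O)c2c(c1)oc1cc(OC)c(OCOC)c(Br)c21
F7 | step 6 | 9-bromo-1,3,7-trimethoxy-8-(methoxymethoxy)dibenzo[b,d]furan | COc1cc(OC)c2c(c1)oc1cc(OC)c(OCOC)c(Br)c21
F8 | step 13 | mono-TBS ether of hydroquinone 19 (silyl group on the hydroxyl beside the ring-E ether) | COc1cc(O[Si](C)(C)C(C)(C)C)c(Oc2cc(OC)cc(OC)c2)c(Oc2c(OC)cc3oc4cc(OC)cc(OC)c4c3c2Br)c1O
F9 | step 13 | O-TBS ether of hexacycle 20 | COc1cc(OC)cc(Oc2c(O[Si](C)(C)C(C)(C)C)cc(OC)c3c2Oc2c(OC)cc4oc5cc(OC)cc(OC)c5c4c2O3)c1
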